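A direct plan would build the pyrrole ring onto 2,5-dibromoaniline A1 by a Gassman oxindole synthesis, which would give racemic 4,7-dibromo-3-(methylsulfanyl)indolin-2-one A2 in one pot.
It would then reduce the sulfur away to 4,7-dibromoindolin-2-one A3 with zinc, turn that lactam into 2,4,7-tribromo-1H-indole A4 with POBr3 and chlorinate C3 last.
Its weakest step would be the ring-forming sulfonium-ylide [2,3]-shift: it would have to deliver carbon to the one free ortho position of an electron-poor aniline, a position flanked by bromine, in a cryogenic one-pot through several unisolated intermediates, so the ring closure would be left to chance.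
The reductive desulfurisation would be a whole step that only removes an auxiliary group (and a racemic C3 centre) that the first step put in: two steps for an unsubstituted oxindole.
The lactam deoxybromination would release HBr onto a free N–H 2-bromoindole that oligomerises in acid; it, and the halogenation of that same unprotected indole after it, would be the steps least welcome on late material.

**Plan of the new route**
- Retrosynthesis: remove N–Boc, cut C2–Br (directed metalation), cut C3–Cl (SEAr), then cut C4–C3a and C7–C7a together in a retro-[4+2], which leads to N-Boc-pyrrole and 2,5-dibromothiophene 1,1-dioxide.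
- Enabling feature: in the benzo ring, C4(Br)–C5H=C6H–C7(Br) is a symmetric 1,4-dibromobutadiene-1,4-diyl unit, i.e. the four carbons of 2,5-dibromothiophene, and C3a–C7a is the 2,3-bond of a pyrrole; the sulfur that holds the diene s-cis leaves as SO2 in the ring-forming step.
- Ring order: the pyrrole ring is bought intact; the benzene ring arises on it in the key step and brings both ring bromines in fixed positions.
- The weak steps do not arise: no sigmatropic closure onto a hindered ortho carbon, no auxiliary group removed in a step of its own, no oxindole and no POBr3; the 2-bromoindole stays N-acylated until a final base-mediated unmasking.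

Key step: step 2

Remark: the target is achiral (1H-indole numbering: C2–Br, C3–Cl, C4–Br, C7–Br); the only stereocentres of the route are the transient ring-fusion centres in step 2.

Step 1
Reactants: 1 2,5-dibromothiophene
Product: 2 2,5-dibromothiophene 1,1-dioxide
Conditions: H2O2 (50% aq.), (CF3CO)2O, CH2Cl2, 0 °C → rt
Reagents that add atoms: hydrogen peroxide, OO (delivered as trifluoroperacetic acid, OOC(=O)C(F)(F)F, formed in the flask with trifluoroacetic anhydride)
Why: Peracid S-oxidation of a thiophene to its 1,1-dioxide, in which trifluoroperacetic acid is electrophilic enough for the electron-poor dibromothiophene, the second oxidation is faster than the first, and the 2,5-bromines slow the Diels–Alder self-dimerisation that makes the parent dioxide unisolable.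

Step 2
Reactants: 2 2,5-dibromothiophene 1,1-dioxide; 3 tert-butyl 1H-pyrrole-1-carboxylate (N-Boc-pyrrole)
Product: 6 tert-butyl 4,7-dibromo-1H-indole-1-carboxylate, via bridged sulfone cycloadduct 4 (not isolated), via cis-3a,7a-dihydroindole 5 (not isolated)
Conditions: 3 (4 equiv), toluene, 100 °C, sealed tube (−SO2); then DDQ (1.2 equiv), rt
Reagents that add atoms: none
Why: Proposed new method: the electron-poor s-cis diene of 2 (C2=C3–C4=C5, its LUMO lowered by the sulfonyl group and two bromines) should add in an inverse-electron-demand [4+2] cycloaddition to the C2=C3 bond of the N-acylpyrrole 3, forming C7–C7a and C4–C3a at once; the strained 7-thiabicyclo[2.2.1]heptene 7,7-dioxide 4 then loses SO2 by cheletropic extrusion to the cis-fused cyclohexadiene 5, from which DDQ takes hydride at C7a (allylic and alpha to nitrogen) and a proton at C3a, so that the benzene ring forms and the pyrrole ring regains its aromaticity. The closest known reaction type is the annulation of halogenated thiophene 1,1-dioxides with alkenes, enol ethers and furans (which react as 2π partners at their 2,3-bond) followed by SO2 loss and dehydrogenation, together with the use of pyrroles as dienophiles toward other electron-poor dienes such as 1,2,4,5-tetrazines; new is the pairing of a 2,5-dibromothiophene dioxide with an N-acylpyrrole. The six-membered ring is closed by an intermolecular suprafacial [4+2] cycloaddition (two sigma bonds), and no five-membered ring is closed. The two stereocentres of 4 and 5 (C3a, C7a) are cis by the suprafacial addition, form as a racemate and are erased by the dehydrogenation, so the endo/exo ratio is without consequence. Regioselectivity is not needed because 2 is C2v-symmetric and its bromines end up on C4 and C7 whichever way it adds; the Boc group keeps the pyrrole from attacking the bromovinyl sulfone as an N- or C-nucleophile, the competing mode in which 3 is the diene is reversible whereas SO2 loss is not, and the excess of 3 should outrun dimerisation of 2 and a second annulation on the C2=C3 bond of 6.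

Step 3
Reactants: 6 tert-butyl 4,7-dibromo-1H-indole-1-carboxylate
Product: 7 tert-butyl 4,7-dibromo-3-chloro-1H-indole-1-carboxylate
Conditions: NCS (1.1 equiv), DMF, 50 °C
Reagents that add atoms: N-chlorosuccinimide, O=C1CCC(=O)N1Cl
Why: Electrophilic aromatic substitution (SEAr) of an N-acylindole with a halenium donor, in which C3 is the enamide beta-carbon whose sigma-complex is an N-acyliminium ion that leaves the benzene sextet intact, the benzo ring is deactivated by its two bromines, and the carbamate excludes N-chlorination and a second halogenation.

Step 4
Reactants: 7 tert-butyl 4,7-dibromo-3-chloro-1H-indole-1-carboxylate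
Product: 9 tert-butyl 2,4,7-tribromo-3-chloro-1H-indole-1-carboxylate, via indol-2-yllithium 8 (not isolated)
Conditions: LiN(i-Pr)2 (1.1 equiv), THF, −78 °C; then BrCl2C–CCl2Br, −78 °C → 0 °C
Reagents that add atoms: 1,2-dibromo-1,1,2,2-tetrachloroethane, BrC(Cl)(Cl)C(Cl)(Cl)Br
Why: Directed ortho-metalation (complex-induced proximity effect of the Boc carbonyl) removes the C2 proton, the most acidic one because it lies between the carbamate nitrogen and the C3 chlorine, with a hindered amide base that does not undergo bromine–lithium exchange at C4 or C7, and the indol-2-yllithium 8 then attacks a bromine of the vicinal dibromide, which fragments to tetrachloroethene and bromide, so that bromine can enter only at C2.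

Step 5
Reactants: 9 tert-butyl 2,4,7-tribromo-3-chloro-1H-indole-1-carboxylate
Product: 10 2,4,7-tribromo-3-chloro-1H-indole
Conditions: K2CO3 (0.2 equiv), MeOH/THF, rt
Reagents that add atoms: none
Why: Base-catalysed methanolysis (transacylation) of an activated N-acylindole, in which methoxide adds to a carbamate carbonyl that is twisted out of conjugation between the C2 and C7 bromines and expels the stabilised tetrahaloindolide, so that the acid-sensitive N–H 2-bromoindole is set free without acid and only in the last step.

**Compound list**
1 | 2,5-dibromothiophene | Brc1ccc(Br)s1 | starting material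
2 | 2,5-dibromothiophene 1,1-dioxide | O=S1(=O)C(Br)=CC=C1Br | intermediate
3 | tert-butyl 1H-pyrrole-1-carboxylate (N-Boc-pyrrole) | CC(C)(C)OC(=O)n1cccc1 | starting material
4 | tert-butyl 4,7-dibromo-3a,4,7,7a-tetrahydro-4,7-epithio-1H-indole-1-carboxylate S,S-dioxide (cis ring fusion, racemic, endo/exo not defined) | CC(C)(C)OC(=O)N1C=C[C@H]2[C@@H]1C1(Br)C=CC2(Br)S1(=O)=O | intermediate
5 | tert-butyl cis-4,7-dibromo-3a,7a-dihydro-1H-indole-1-carboxylate (racemic) | CC(C)(C)OC(=O)N1C=C[C@H]2[C@@H]1C(Br)=CC=C2Br | intermediate
6 | tert-butyl 4,7-dibromo-1H-indole-1-carboxylate | CC(C)(C)OC(=O)n1ccc2c(Br)ccc(Br)c12 | intermediate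
7 | tert-butyl 4,7-dibromo-3-chloro-1H-indole-1-carboxylate | CC(C)(C)OC(=O)n1cc(Cl)c2c(Br)ccc(Br)c12 | intermediate
8 | tert-butyl 4,7-dibromo-3-chloro-2-lithio-1H-indole-1-carboxylate | CC(C)(C)OC(=O)n1c([Li])c(Cl)c2c(Br)ccc(Br)c12 | intermediate
9 | tert-butyl 2,4,7-tribromo-3-chloro-1H-indole-1-carboxylate | CC(C)(C)OC(=O)n1c(Br)c(Cl)c2c(Br)ccc(Br)c12 | intermediate
10 | 2,4,7-tribromo-3-chloro-1H-indole | Clc1c(Br)[nH]c2c(Br)ccc(Br)c12 | target

Total step count: 5. Longest linear sequence: 5 steps (1 → 2 → 6 → 7 → 9 → 10; 3 enters in step 2).

**Steps most likely to fail**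

Step 2. The dearomative cycloaddition may be slower than thermal dimerisation of the diene, or the Boc group may be lost on prolonged heating. The fallback would set out from 2 and use a non-aromatic, more electron-rich dienophile, commercial tert-butyl 2,3-dihydro-1H-pyrrole-1-carboxylate (CC(C)(C)OC(=O)N1CCC=C1), in the known annulation of halothiophene dioxides with electron-rich alkenes. Cycloaddition in toluene at 80 °C with loss of SO2 should give tert-butyl cis-4,7-dibromo-2,3,3a,7a-tetrahydro-1H-indole-1-carboxylate F1. DDQ at rt should aromatise the six-membered ring to tert-butyl 4,7-dibromo-2,3-dihydro-1H-indole-1-carboxylate F2, and a second dehydrogenation (excess DDQ, 1,4-dioxane, 100 °C) would bring the route back at 6.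

Step 4. Metalation may compete at C5 or C6 next to a ring bromine, with loss of LiBr or halogen migration, or the Boc group may shift from N to C2 if 8 warms before the quench. The fallback would avoid strong base and set out from 7. Methanolysis (K2CO3, MeOH) would give 4,7-dibromo-3-chloro-1H-indole F3. Iridium-catalysed C–H borylation ([Ir(OMe)(cod)]2, 4,4'-di-tert-butyl-2,2'-bipyridine, B2pin2, THF, 60 °C) would go to C2, the site N–H indoles offer when C3 and C7 are blocked, and give 4,7-dibromo-3-chloro-2-(4,4,5,5-tetramethyl-1,3,2-dioxaborolan-2-yl)-1H-indole F4. Bromodeboronation with CuBr2 in MeOH/H2O at 80 °C would then join the route at 10.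

Step 3. Chlorination of an N-acylated, doubly brominated indole may be sluggish, and forcing it may cost the Boc group or selectivity. The fallback would chlorinate before aromatisation and set out from 5. After the cycloaddition and SO2 loss, NCS at 0 °C would chlorinate the enecarbamate beta-carbon of 5 (the known beta-halogenation of enamides through an N-acyliminium ion and proton loss) to give tert-butyl cis-4,7-dibromo-3-chloro-3a,7a-dihydro-1H-indole-1-carboxylate F5. DDQ would then dehydrogenate it and rejoin the route at 7.

**Further compounds**
F1 | step 2 | tert-butyl cis-4,7-dibromo-2,3,3a,7a-tetrahydro-1H-indole-1-carboxylate (racemic) | CC(C)(C)OC(=O)N1CC[C@H]2[C@@H]1C(Br)=CC=C2Br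
F2 | step 2 | tert-butyl 4,7-dibromo-2,3-dihydro-1H-indole-1-carboxylate | CC(C)(C)OC(=O)N1CCc2c(Br)ccc(Br)c21
F3 | step 4 | 4,7-dibromo-3-chloro-1H-indole | Clc1c[nH]c2c(Br)ccc(Br)c12
F4 | step 4 | 4,7-dibromo-3-chloro-2-(4,4,5,5-tetramethyl-1,3,2-dioxaborolan-2-yl)-1H-indole | CC1(C)OB(OC1(C)C)c1[nH]c2c(Br)ccc(Br)c2c1Cl
F5 | step 3 | tert-butyl cis-4,7-dibromo-3-chloro-3a,7a-dihydro-1H-indole-1-carboxylate (racemic) | CC(C)(C)OC(=O)N1C=C(Cl)[C@H]2[C@@H]1C(Br)=CC=C2Br
A1 | direct plan | 2,5-dibromoaniline | Nc1cc(Br)ccc1Br
A2 | direct plan | rac-4,7-dibromo-3-(methylsulfanyl)indolin-2-one | CSC1C(=O)Nc2c(Br)ccc(Br)c12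
A3 | direct plan | 4,7-dibromoindolin-2-one | O=C1Cc2c(Br)ccc(Br)c2N1
A4 | direct plan | 2,4,7-tribromo-1H-indole | Brc1cc2c(Br)ccc(Br)c2[nH]1
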